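The nine-membered oxacycle O–C3–C4–C5–C6–C7–C8–C9–C10 that bridges the furanone is not closed as such. It is made one atom larger, as a ten-membered cyclic sulfone with SO2 between C4 and C5, closed by thiolate SN2 displacement. A Ramberg–Bäcklund rearrangement then excises SO2, so that ring contraction and the Z C4=C5 double bond arise in one operation. The step exploits the C4–H bond, acidified by the sulfone and, through C3=C2, by the C1 carbonyl. C10 is bought with (S)-citramalic acid and C6 with a butenolide; C7 and C8 are relayed by substrate control.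

Key step: step 16

Remark on numbering: atom labels are germacrane numbers of the target: C1 furanone carbonyl, C2 furanone CH, C3 furanone O-bearing sp2 carbon, C4 (carries C15H2OH), C5, C6 (lactone oxygen), C7, C8 (ester oxygen), C9, C10 (quaternary, carries C14 methyl and the ring oxygen O1), C11, C12 (lactone carbonyl), C13 (exocyclic CH2). C4 in compounds 19–24 and C11 in 26 and 27 are formed as epimer mixtures; both centres become sp2 later.

Step 1
Reactants: 1 (S)-citramalic acid
Product: 2 dioxolanone acid
Conditions: 2,2-dimethoxypropane, TsOH (cat.), acetone, rt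
Reagents that add atoms: 2,2-dimethoxypropane, COC(C)(C)OC
Why: Acid-catalysed transacetalisation closes the five-membered 1,3-dioxolan-4-one on the α-hydroxy acid unit (C10–O and C1) in preference to a six-membered ring, which leaves the C8 carboxyl free and does not touch the C10 stereocentre.

Step 2
Reactants: 2 dioxolanone acid
Product: 3 dioxolanone alcohol
Conditions: BH3·SMe2, THF, 0 °C to rt; MeOH quench
Reagents that add atoms: none
Why: Borane reduces the free carboxylic acid chemoselectively in the presence of the dioxolanone ester (chemoselective borane reduction of a carboxylic acid).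

Step 3
Reactants: 3 dioxolanone alcohol
Product: 4 dioxolanone aldehyde
Conditions: TEMPO (10 mol %), PhI(OAc)2, CH2Cl2, rt
Reagents that add atoms: none
Why: The nitroxyl-catalysed oxidation of a primary alcohol stops at the aldehyde and is neutral enough to leave the dioxolanone intact.

Step 4
Reactants: 5 (S)-5-(hydroxymethyl)furan-2(5H)-one
Product: 6 butenolide tosylate
Conditions: TsCl, pyridine, CH2Cl2, 0 °C
Reagents that add atoms: 4-toluenesulfonyl chloride, Cc1ccc(cc1)S(=O)(=O)Cl
Why: Sulfonylation of the primary alcohol with a weak base at 0 °C avoids γ-deprotonation of the butenolide, so C6 keeps its configuration and C5 already carries the leaving group for the later sulfur introduction.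

Step 5
Reactants: 4 dioxolanone aldehyde, 6 butenolide tosylate (1.5 equiv)
Product: 7 trans keto lactone
Conditions: (nBu4N)4W10O32 (2 mol %), MeCN, 390 nm LEDs, rt
Reagents that add atoms: none
Why: The excited decatungstate abstracts the formyl hydrogen of 4, the nucleophilic acyl radical adds to the β-carbon C7 of the butenolide anti to the C6 CH2OTs group (Giese-type radical hydroacylation) and back hydrogen transfer to C11 closes the cycle, which sets C7 trans to C6.

Step 6
Reactants: 7 trans keto lactone
Product: 8 hydroxy keto ester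
Conditions: camphorsulfonic acid (10 mol %), MeOH, rt
Reagents that add atoms: methanol, CO
Why: Acid-catalysed methanolysis of the activated dioxolanone (an acetal ester) releases acetone and unmasks the tertiary C10 hydroxyl that directs the next step, while the γ-lactone and the tosylate are inert.

Step 7
Reactants: 8 hydroxy keto ester
Product: 10 bis-lactone, via syn-diol ester 9 (not isolated)
Conditions: Et2BOMe (1.1 equiv, removed unchanged by MeOH co-evaporation), THF/MeOH 4:1, −78 °C; NaBH4; AcOH quench; then PPTS (cat.), CH2Cl2, rt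
Reagents that add atoms: none
Why: Narasaka–Prasad reduction of the boron chelate of the β-hydroxy ketone by external hydride gives the 1,3-syn diol (C8–O syn to C10–O), which is also the Felkin–Anh sense with respect to C7, so both elements set C8; the new hydroxyl then lactonises onto the C1 ester in a five-membered ring.

Step 8
Reactants: 10 bis-lactone
Product: 11 silylated bis-lactone
Conditions: 1-(trimethylsilyl)imidazole, CH2Cl2, rt
Reagents that add atoms: 1-(trimethylsilyl)imidazole, C[Si](C)(C)n1ccnc1
Why: Neutral silylation of the hindered tertiary alcohol prevents an α-alkoxide from deactivating the neighbouring C1 lactone carbonyl in the next step.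

Step 9
Reactants: 11 silylated bis-lactone, 12 tert-butyl(but-3-yn-1-yloxy)dimethylsilane
Product: 14 hydroxy ynone, via lithium lactone enolate 13 (not isolated)
Conditions: LiN(SiMe3)2 (1.1 equiv), THF, −78 °C; then the lithium acetylide of 12 (12, nBuLi, THF, −78 °C; 1.5 equiv), −78 to −40 °C; AcOH, −78 °C
Reagents that add atoms: none
Why: The lactone that has α-hydrogens (C11) is protected in the flask as its lithium enolate, whereas the C1 lactone has a quaternary α-carbon and cannot enolise, so the acetylide adds only there and the hemiketal alkoxide collapses to the ynone on quench (acetylide addition to a lactone); no stereocentre is touched.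

Step 10
Reactants: 14 hydroxy ynone
Product: 16 furanone alcohol, via dihydroxy ynone 15 (not isolated)
Conditions: AcOH/THF/H2O 3:1:1, 0 °C; then AuCl3 (5 mol %), CH2Cl2, rt
Reagents that add atoms: none
Why: Mild aqueous acid removes the tertiary trimethylsilyl ether and gold-catalysed 5-endo-dig addition of the C10 hydroxyl to the activated ynone gives the 3(2H)-furanone (cycloisomerisation of a γ-hydroxy ynone), the 7-endo mode open to the C8 hydroxyl being slower.

Step 11
Reactants: 16 furanone alcohol
Product: 17 isobutyrate tosylate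
Conditions: isobutyric anhydride, Et3N, DMAP (cat.), CH2Cl2, 0 °C
Reagents that add atoms: isobutyric anhydride, CC(C)C(=O)OC(=O)C(C)C
Why: DMAP-catalysed acylation of the secondary C8 alcohol is fast, and the trans relationship of C8 and C5 on the lactone keeps the alcohol from displacing the tosylate.

Step 12
Reactants: 17 isobutyrate tosylate
Product: 18 thioacetate
Conditions: KSC(O)CH3, DMF, 40 °C
Reagents that add atoms: potassium thioacetate, CC(=O)[S-].[K+]
Why: SN2 displacement of the primary tosylate at C5 by the soft, weakly basic thioacetate anion.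

Step 13
Reactants: 18 thioacetate
Product: 19 C4 bromide
Conditions: NBS (1.05 equiv), AIBN (cat.), PhCF3, 80 °C
Reagents that add atoms: N-bromosuccinimide, O=C1CCC(=O)N1Br
Why: Wohl–Ziegler bromination is selective for the C4 methylene because it is allylic to the furanone C3=C2 bond and its radical is delocalised into the enone; the new C4 centre is not controlled and need not be.

Step 14
Reactants: 19 C4 bromide
Product: 21 cyclic sulfide, via bromo thiol 20 (not isolated)
Conditions: K2CO3, degassed MeOH/THF, 1 mM, slow addition, 0 °C to rt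
Reagents that add atoms: none
Why: Methanolysis frees the thiolate, which closes the ten-membered ring by intramolecular SN2 at the activated secondary bromide under high dilution (macrocyclic thioether formation).

Step 15
Reactants: 21 cyclic sulfide
Product: 22 cyclic sulfone
Conditions: mCPBA (2.2 equiv), NaHCO3, CH2Cl2, 0 °C to rt
Reagents that add atoms: 3-chloroperoxybenzoic acid, OOC(=O)c1cccc(Cl)c1
Why: Peracid oxidises sulfur chemoselectively, since the electron-poor enone double bond and the acylated oxygens do not react.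

Step 16
Reactants: 22 cyclic sulfone
Product: 25 nine-membered Z alkene, via chloro sulfone 23 (not isolated), via episulfone 24 (not isolated)
Conditions: LiN(SiMe3)2 (1.05 equiv), THF, −78 °C; C2Cl6 (1.1 equiv); then KOtBu (3 equiv), −78 to 0 °C
Reagents that add atoms: none
Why: Ramberg–Bäcklund rearrangement: one equivalent of amide base removes the C4 proton (acidified by the sulfone and, through C3=C2, by the C1 carbonyl) and hexachloroethane chlorinates this carbon; tert-butoxide then deprotonates C5, the carbanion displaces chloride from C4 to give the thiirane dioxide 24, and cheletropic loss of SO2 leaves the C4=C5 double bond. The closest known reaction type is the Ramberg–Bäcklund ring contraction of medium-ring and macrocyclic α-halo sulfones. The only ring closed is the transient three-membered episulfone (3-exo-tet), and the ten-membered ring O1–C3–C4–S–C5–C6–C7–C8–C9–C10 thereby contracts to the nine-membered oxacycle. No stereocentre is created, and the double bond should be Z because only the cis-fused episulfone fits across the ring and a ring-trans alkene in the bridged nine-membered ring would be prohibitively strained. The step needs chlorination at C4 and not at C5 or C11, which the far higher acidity of C4–H secures, and 1,3-elimination faster than β-elimination of the C6 lactone oxygen from the C5 carbanion, which low temperature and the fast intramolecular displacement favour.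

Step 17
Reactants: 25 nine-membered Z alkene
Product: 28 α-methylene lactone, via Mannich base 26 (not isolated), via ammonium iodide 27 (not isolated)
Conditions: LiN(SiMe3)2 (1.1 equiv), THF, −78 °C; Eschenmoser's salt, −78 to 0 °C; then MeI, MeOH, rt; then NaHCO3 (aq), CH2Cl2, rt
Reagents that add atoms: Eschenmoser's salt (N,N-dimethylmethyleneiminium iodide), C=[N+](C)C.[I-]
Why: Kinetic deprotonation should occur at the lactone α-methylene C11, which is more acidic and less hindered than the isobutyrate α-CH, and Mannich reaction, N-methylation and E1cB loss of trimethylamine give the exocyclic methylene (Eschenmoser methylenation).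

Step 18
Reactants: 28 α-methylene lactone
Product: 29 target
Conditions: HF·pyridine, THF/pyridine, 0 °C
Reagents that add atoms: none
Why: Fluoride cleaves the primary silyl ether under buffered, weakly acidic conditions that spare the α-methylene lactone, the isobutyrate and the furanone.

Compound list
1 | (S)-citramalic acid, (2S)-2-hydroxy-2-methylbutanedioic acid | C[C@](O)(CC(=O)O)C(=O)O | starting material
2 | 2-[(4S)-2,2,4-trimethyl-5-oxo-1,3-dioxolan-4-yl]acetic acid | C[C@@]1(CC(=O)O)OC(C)(C)OC1=O | intermediate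
3 | (5S)-5-(2-hydroxyethyl)-2,2,5-trimethyl-1,3-dioxolan-4-one | C[C@@]1(CCO)OC(C)(C)OC1=O | intermediate
4 | 2-[(4S)-2,2,4-trimethyl-5-oxo-1,3-dioxolan-4-yl]acetaldehyde | C[C@@]1(CC=O)OC(C)(C)OC1=O | intermediate
5 | (S)-5-(hydroxymethyl)furan-2(5H)-one | O=C1C=C[C@@H](CO)O1 | starting material
6 | [(2S)-5-oxo-2,5-dihydrofuran-2-yl]methyl 4-methylbenzenesulfonate | O=C1C=C[C@@H](COS(=O)(=O)c2ccc(C)cc2)O1 | intermediate
7 | [(2S,3S)-5-oxo-3-{2-[(4S)-2,2,4-trimethyl-5-oxo-1,3-dioxolan-4-yl]acetyl}oxolan-2-yl]methyl 4-methylbenzenesulfonate (2,3-trans) | C[C@@]1(CC(=O)[C@H]2CC(=O)O[C@@H]2COS(=O)(=O)c3ccc(C)cc3)OC(C)(C)OC1=O | intermediate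
8 | methyl (2S)-2-hydroxy-2-methyl-4-oxo-4-[(2S,3S)-5-oxo-2-(tosyloxymethyl)oxolan-3-yl]butanoate | COC(=O)[C@@](C)(O)CC(=O)[C@H]1CC(=O)O[C@@H]1COS(=O)(=O)c2ccc(C)cc2 | intermediate
9 | methyl (2S,4R)-2,4-dihydroxy-2-methyl-4-[(2S,3R)-5-oxo-2-(tosyloxymethyl)oxolan-3-yl]butanoate (2,4-syn diol) | COC(=O)[C@@](C)(O)C[C@@H](O)[C@H]1CC(=O)O[C@@H]1COS(=O)(=O)c2ccc(C)cc2 | intermediate
10 | [(2S,3R)-3-[(2R,4S)-4-hydroxy-4-methyl-5-oxooxolan-2-yl]-5-oxooxolan-2-yl]methyl 4-methylbenzenesulfonate | O=C1O[C@H](C[C@]1(C)O)[C@H]2CC(=O)O[C@@H]2COS(=O)(=O)c3ccc(C)cc3 | intermediate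
11 | trimethylsilyl ether of 10 at the tertiary C10 hydroxyl | O=C1O[C@H](C[C@]1(C)O[Si](C)(C)C)[C@H]2CC(=O)O[C@@H]2COS(=O)(=O)c3ccc(C)cc3 | intermediate
12 | tert-butyl(but-3-yn-1-yloxy)dimethylsilane | C#CCCO[Si](C)(C)C(C)(C)C | starting material
13 | lithium enolate of 11, enolised at C11–C12 of the tosyloxymethyl lactone | O=C1O[C@H](C[C@]1(C)O[Si](C)(C)C)[C@H]2C=C(O[Li])O[C@@H]2COS(=O)(=O)c3ccc(C)cc3 | intermediate
14 | (6S,7R,8R,10S) hydroxy ynone: C1 ketone joined to C≡C–CH2CH2OTBS, C10 OTMS, C8 OH, 6,12-lactone, C5 OTs | CC(C)(C)[Si](C)(C)OCCC#CC(=O)[C@@](C)(O[Si](C)(C)C)C[C@@H](O)[C@H]1CC(=O)O[C@@H]1COS(=O)(=O)c2ccc(C)cc2 | intermediate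
15 | (6S,7R,8R,10S) dihydroxy ynone, as 14 with free C10 OH | CC(C)(C)[Si](C)(C)OCCC#CC(=O)[C@@](C)(O)C[C@@H](O)[C@H]1CC(=O)O[C@@H]1COS(=O)(=O)c2ccc(C)cc2 | intermediate
16 | (6S,7R,8R,10S) 3(2H)-furanone with C3 side chain CH2CH2OTBS, C10 methyl, C8 OH, 6,12-lactone, C5 OTs | CC(C)(C)[Si](C)(C)OCCC1=CC(=O)[C@](C)(C[C@@H](O)[C@H]2CC(=O)O[C@@H]2COS(=O)(=O)c3ccc(C)cc3)O1 | intermediate
17 | C8 isobutyrate of 16 | CC(C)(C)[Si](C)(C)OCCC1=CC(=O)[C@](C)(C[C@@H](OC(=O)C(C)C)[C@H]2CC(=O)O[C@@H]2COS(=O)(=O)c3ccc(C)cc3)O1 | intermediate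
18 | C5 S-acetyl thioester corresponding to 17 | CC(C)(C)[Si](C)(C)OCCC1=CC(=O)[C@](C)(C[C@@H](OC(=O)C(C)C)[C@H]2CC(=O)O[C@@H]2CSC(C)=O)O1 | intermediate
19 | C4 bromide of 18 (C4 epimers) | CC(C)(C)[Si](C)(C)OCC(Br)C1=CC(=O)[C@](C)(C[C@@H](OC(=O)C(C)C)[C@H]2CC(=O)O[C@@H]2CSC(C)=O)O1 | intermediate
20 | C5 thiol of 19 (C4 epimers) | CC(C)(C)[Si](C)(C)OCC(Br)C1=CC(=O)[C@](C)(C[C@@H](OC(=O)C(C)C)[C@H]2CC(=O)O[C@@H]2CS)O1 | intermediate
21 | (6S,7R,8R,10S) ten-membered cyclic sulfide, ring O1–C3–C4–S–C5–C6–C7–C8–C9–C10, fused to the furanone and the 6,12-lactone; C4 CH2OTBS, C8 isobutyrate (C4 epimers) | CC(C)(C)[Si](C)(C)OCC1SC[C@H]2OC(=O)C[C@@H]2[C@H](OC(=O)C(C)C)C[C@]3(C)OC1=CC3=O | intermediate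
22 | S,S-dioxide of 21 | CC(C)(C)[Si](C)(C)OCC1S(=O)(=O)C[C@H]2OC(=O)C[C@@H]2[C@H](OC(=O)C(C)C)C[C@]3(C)OC1=CC3=O | intermediate
23 | C4 chloro derivative of 22 | CC(C)(C)[Si](C)(C)OCC1(Cl)S(=O)(=O)C[C@H]2OC(=O)C[C@@H]2[C@H](OC(=O)C(C)C)C[C@]3(C)OC1=CC3=O | intermediate
24 | cis-fused thiirane 1,1-dioxide across C4–C5 on the nine-membered oxacycle | CC(C)(C)[Si](C)(C)OCC14C(S4(=O)=O)[C@H]2OC(=O)C[C@@H]2[C@H](OC(=O)C(C)C)C[C@]3(C)OC1=CC3=O | intermediate
25 | (4Z,6R,7R,8R,10S) nine-membered oxacycle: 15-O-TBS, 11,13-dihydro form of the target | CC(C)(C)[Si](C)(C)OC/C1=C/[C@H]2OC(=O)C[C@@H]2[C@H](OC(=O)C(C)C)C[C@]3(C)OC1=CC3=O | intermediate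
26 | C11 dimethylaminomethyl derivative of 25 (C11 epimers) | CC(C)(C)[Si](C)(C)OC/C1=C/[C@H]2OC(=O)C(CN(C)C)[C@@H]2[C@H](OC(=O)C(C)C)C[C@]3(C)OC1=CC3=O | intermediate
27 | trimethylammonium iodide of 26 | CC(C)(C)[Si](C)(C)OC/C1=C/[C@H]2OC(=O)C(C[N+](C)(C)C)[C@@H]2[C@H](OC(=O)C(C)C)C[C@]3(C)OC1=CC3=O.[I-] | intermediate
28 | 15-O-TBS ether of the target | CC(C)(C)[Si](C)(C)OC/C1=C/[C@H]2OC(=O)C(=C)[C@@H]2[C@H](OC(=O)C(C)C)C[C@]3(C)OC1=CC3=O | intermediate
29 | CNP0176924.2, (4Z,6R,7R,8R,10S) | C=C1C(=O)O[C@@H]2/C=C(/CO)C3=CC(=O)[C@](C)(C[C@@H](OC(=O)C(C)C)[C@@H]12)O3 | target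

Total step count: 18. Longest linear sequence: 17 steps (steps 1–3 and 5–18, from (S)-citramalic acid); step 4 is a one-step branch.

Steps most likely to fail

1. Step 16. The C5 carbanion may expel the C6 lactone oxygen by β-elimination faster than it closes the episulfone, and excess base may move the new double bond towards C6. The fallback sets out from sulfide 21 and comes back at 25. S-Methylation of 21 with methyl triflate (CH2Cl2, 0 °C) should give the S-methylsulfonium triflate F1. KOtBu in THF generates the ylide at C4, and its Stevens [1,2]-shift moves C5 from sulfur to C4, which contracts the ring to the nine-membered methylthio compound F2. One equivalent of mCPBA at −78 °C gives the methyl sulfoxide F3. Thermal syn-elimination of methanesulfenic acid in toluene at 110 °C should take the C5 hydrogen, not the C15 hydrogen next to oxygen, and deliver 25.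

2. Step 9. Incomplete enolisation or proton exchange between the lactone enolate and the acetylide would let the nucleophile attack the wrong lactone or fail to add. The fallback sets out from 7 and comes back at 16. Morpholine (THF, rt) opens the activated dioxolanone of 7 with loss of acetone and should give the morpholine amide hydroxy ketone F4. Narasaka–Prasad reduction (Et2BOMe, NaBH4, −78 °C) gives the syn-diol amide F5, which does not lactonise. 2,2-Dimethoxypropane with PPTS gives the acetonide F6. The alkynylmagnesium bromide made from 12 and EtMgBr (THF, 0 °C) adds to the morpholine amide, which stops at the ketone stage and reacts faster than the γ-lactone, to give the ynone acetonide F7. Aqueous acetic acid removes the acetonide to give 15, and AuCl3 closes the furanone to 16 as in step 10.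

3. Step 5. Hydrogen abstraction at other C–H bonds (for instance C6–H of the butenolide) or slow addition of the acyl radical to the β-substituted acceptor may give low conversion and telomers. The fallback sets out from 3 (with 6) and comes back at 7. Alcohol 3 with I2, PPh3 and imidazole gives the primary iodide F8. NaNO2 in DMF gives the nitro compound F9. DBU-catalysed Michael addition of its nitronate to butenolide 6 (MeCN, 0 °C), anti to the C6 substituent, gives the nitro lactone F10. A reductive Nef reaction (TiCl3, NH4OAc buffer, THF/H2O) converts the secondary nitro group into the C8 ketone 7.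

Further compounds
F1 | step 16 | S-methylsulfonium triflate of sulfide 21 | CC(C)(C)[Si](C)(C)OCC1[S+](C)C[C@H]2OC(=O)C[C@@H]2[C@H](OC(=O)C(C)C)C[C@]3(C)OC1=CC3=O.[O-]S(=O)(=O)C(F)(F)F
F2 | step 16 | nine-membered oxacycle with methylthio group at C4 (Stevens product) | CC(C)(C)[Si](C)(C)OCC1(SC)C[C@H]2OC(=O)C[C@@H]2[C@H](OC(=O)C(C)C)C[C@]3(C)OC1=CC3=O
F3 | step 16 | methyl sulfoxide of F2 | CC(C)(C)[Si](C)(C)OCC1(S(C)=O)C[C@H]2OC(=O)C[C@@H]2[C@H](OC(=O)C(C)C)C[C@]3(C)OC1=CC3=O
F4 | step 9 | morpholine amide hydroxy ketone (C1 amide, C10 OH, C8 ketone) | O=C(N1CCOCC1)[C@@](C)(O)CC(=O)[C@H]2CC(=O)O[C@@H]2COS(=O)(=O)c3ccc(C)cc3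
F5 | step 9 | syn-diol morpholine amide | O=C(N1CCOCC1)[C@@](C)(O)C[C@@H](O)[C@H]2CC(=O)O[C@@H]2COS(=O)(=O)c3ccc(C)cc3
F6 | step 9 | acetonide of F5 across the C8 and C10 oxygens | O=C(N1CCOCC1)[C@]2(C)C[C@@H](OC(C)(C)O2)[C@H]3CC(=O)O[C@@H]3COS(=O)(=O)c4ccc(C)cc4
F7 | step 9 | ynone acetonide | CC(C)(C)[Si](C)(C)OCCC#CC(=O)[C@]1(C)C[C@@H](OC(C)(C)O1)[C@H]2CC(=O)O[C@@H]2COS(=O)(=O)c3ccc(C)cc3
F8 | step 5 | (5S)-5-(2-iodoethyl)-2,2,5-trimethyl-1,3-dioxolan-4-one | C[C@@]1(CCI)OC(C)(C)OC1=O
F9 | step 5 | (5S)-2,2,5-trimethyl-5-(2-nitroethyl)-1,3-dioxolan-4-one | C[C@@]1(CC[N+](=O)[O-])OC(C)(C)OC1=O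
F10 | step 5 | trans nitro lactone, Michael adduct of F9 and 6 (C8 epimers) | C[C@@]1(CC([N+](=O)[O-])[C@H]2CC(=O)O[C@@H]2COS(=O)(=O)c3ccc(C)cc3)OC(C)(C)OC1=O
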